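The noon run takes 20.0 h to bring its target to 18.6% of the starting material charged, and a run this slow lets me read a slope from its readings by hand.

| setting | noon | autumn | Friday's | Tuesday's | Wednesday's |
|---|---|---|---|---|---|
| starting material | 0.050 M | 0.050 M | 0.050 M | 0.050 M | 0.050 M |
| second substrate | 2 equiv | 2 equiv | 2.00 equiv | 2.00 equiv | 2.00 equiv |
| reagent | 0.60 equiv | 0.60 equiv | 0.600 equiv | 2.00 equiv | 6.00 equiv |
| free catalyst | 0.48 mol% | 0.16 mol% | 0.32 mol% | 0.32 mol% | 0.32 mol% |
| remark | run made earlier | run made earlier |  |  |  |
| time |  |  | 50 h | 50 h | 50 h |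

- noon (time / h: target / %, starting material / %): 1.33: 1.6, 97.7; 2.00: 1.9, 97.7; 3.00: 3.1, 96.0; 5.00: 5.7, 94.0; 8.00: 9.8, 90.1; 12.0: 13.3, 87.1; 20.0: 18.6, 79.9
- autumn (time / h: target / %, starting material / %): 1.33: 0.7, 100.1; 2.00: 1.3, 99.2; 3.00: 0.4, 98.2; 5.00: 2.1, 97.1; 8.00: 3.8, 96.4; 12.0: 5.3, 94.0; 20.0: 7.2, 91.0

(standard deviation of a reading: 0.5 percentage points)

- "hardly changes" means that all values lie within two and a half points (for a concentration: within two and a half percent of the largest)

* [target] at the end for Friday's, Tuesday's, Wednesday's, in this order
* how the row runs (rises, then falls / falls all the way / rises all the way / falls, then rises / hardly changes)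

I pool the noon and autumn runs, dividing the target gained by the catalyst charged and by the hours. Up to 20.0 h this gives a mean rate of 2.02 h⁻¹. Between 12.0 h and 20.0 h it gives 1.41 h⁻¹, which is slower, so the curve bends. I therefore replace it by two straight pieces, the mean rate up to 20.0 h and the late rate held for the remaining 30.0 h. That gives the turnover count at the end, the moles of target standing per mole of catalyst charged, 82.5. The pooled late gain of 7.2 percentage points carries a scatter of 1 point, so the count is uncertain by about 5.86. For Friday's flask, with 0.32 mol% of catalyst, the count gives 0.0132 M.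

The weak link is reagent, which neither run varied. As a judgement, I read the catalyst as sitting in a resting state that waits for reagent, so I scale the count with the reagent charge. Tuesday's flask then gives 0.0440 M. Wednesday's flask reckons to 264% of the starting material, more than was charged, so I cap it at 0.050 M. My row rises.

The forecast, below my Friday's figure, reads 0.009 M, 0.0091 M, 0.0091 M, a row that hardly changes, on the ground that “I expect catalyst turnover capacity, not reagent, to set the yield”.

The flasks give 0.0134 M, 0.0353 M, 0.0186 M, a row that rises, then falls.

    starting material + free catalyst ⇌ catalyst intermediate A (K = 270 M⁻¹, k = 48.0 M⁻¹ min⁻¹)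
    reagent + catalyst intermediate A → free catalyst + target (k = 2.20 M⁻¹ min⁻¹)
    second substrate + free catalyst ⇌ catalyst intermediate B (K = 360 M⁻¹, k = 16.0 M⁻¹ min⁻¹)
    reagent + catalyst intermediate B → free catalyst + second product (k = 8.40 M⁻¹ min⁻¹)
    free catalyst + target → free catalyst + over-reaction product (k = 2.80 M⁻¹ min⁻¹)
    2 second substrate → homo dimer (k = 0.0370 M⁻¹ min⁻¹)

Friday's target comes to 83.8 turnovers per catalyst against my 82.5, and at 50.0 h it is still made 4.54 times as fast as it is used up, faster. Scaled to Tuesday's reagent, the count gives 88.0% of the starting material turned over. Tuesday's flask has used 91.8%, of which 70.6% stands as target and 21.1% as over-reaction product.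

The data are calculated with made-up constants.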